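All runs are simulated for substances that don't exist.

The substrate stops.

| flask | substrate | partner | capture agent | remark | time |
|---|---|---|---|---|---|
| midnight | 20 mM (fed, over 2.5 h) | 1.05 equiv | 28 mM | run made earlier |  |
| noon | 20 mM (fed, over 2.5 h) | 1.05 equiv | 44 mM | run made earlier |  |
| flask | 20 mM (fed, over 2.5 h) | 1.05 equiv | 20.0 mM |  | 25 h |

| run | time / h | substrate / % | product / % | trapped intermediate / % |
|---|---|---|---|---|
| midnight | 4.00 | 93.4 | 3.6 | 3.7 |
| midnight | 8.00 | 92.8 | 4.0 | 2.2 |
| midnight | 12.0 | 94.4 | 3.7 | 4.9 |
| midnight | 15.0 | 93.5 | 2.8 | 3.1 |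
| midnight | 20.0 | 93.7 | 4.6 | 4.1 |
| noon | 1.50 | 52.4 | 2.4 | 3.3 |
| noon | 3.00 | 94.6 | 4.4 | 3.7 |
| noon | 6.00 | 94.7 | 4.4 | 3.8 |
| noon | 10.0 | 93.6 | 3.7 | 2.9 |
| noon | 20.0 | 93.7 | 6.4 | 3.2 |

(readings scatter by 1 percentage point)

* part of the substrate gone at 25 h
* the product standing at 25 h, as a percentage of the substrate charged
* the trapped intermediate standing at 25 h, as a percentage of the substrate charged

- percentages count the whole charge, also what has not yet gone in

- I start from the symmetric count, one partner for one substrate: a partner yield of 100% is the zero of my scale.
- After the feed, the midnight and noon readings average 6.18% of the substrate gone, so the partner yield reads 5.88%: the substrate gone per equivalent of partner charged, far below the count.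
- Time: by hand, a slow reaction keeps creeping, but the noon substrate readings stay flat within the scatter from 3.00 h to 20.0 h, so I add nothing for 25 h.
- Feed: by hand, consumption follows the dosing, but at 1.50 h in the noon run 7.60% of the charge is already gone, which reads like the final figure before the feed ends.
- Capture agent: by hand, more of it should take more intermediate, but trapped intermediate reads 3.60% at 28 mM and 3.38% at 44 mM, so I keep the yield at 20.0 mM, though that lies outside the tested range.
- Partner: both runs hold it at 1.05 equiv, so they do not test it; by hand, I suppose the substrate gone follows the partner charged, so my reckoning for the flask is yield times equivalents, 6.18% gone.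
- The forecast gives 6.5% gone, 4.2% product and 3.3% trapped intermediate, saying “The run has stalled rather than being slow.” Its conversion stands a little above mine.
- The flask gives 6.37% gone, 3.51% product and 2.86% trapped intermediate, within the forecast's margins.

    substrate + partner → product (k = 0.0580 M⁻¹ s⁻¹)
    partner → decomposed reagent (k = 0.00160 s⁻¹)
    substrate + partner → intermediate A (k = 0.0570 M⁻¹ s⁻¹)
    intermediate B → product (k = 2.40 × 10⁻⁵ s⁻¹)
    intermediate A ⇌ intermediate B (K = 1.30, k = 1.90 × 10⁻⁴ s⁻¹)
    capture agent + intermediate A → trapped intermediate (k = 0.0130 M⁻¹ s⁻¹)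

- At 25 h the partner, the limiting reagent, stands at 0% in the flask, beside 19.7 mM of decomposed reagent. The partner yield I read, 5.88%, gave 6.18% gone on this flask's 1.05 equiv; the flask's own substrate gone per equivalent of partner charged is 6.07%.
- For the neighbour flask with 4.20 equiv of partner, the carried yield gives 24.7% of the substrate gone. The computed neighbour flask has 14.8% gone, a partner yield of 3.52%.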